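**Retrosynthetic overview**

1. Target ⇒ diol in which both free hydroxyls are acetylated last; the angelate is carried from the first C–O bond-forming step.
2. Side chain: the C2′ methyl stereocentre ⇒ face-selective hydrogenation of a 1,1-disubstituted alkene; the C3′–C4′ bond and C4′ carbinol ⇒ asymmetric allylchromium addition to 3-methylbut-2-enal; the allyl chloride ⇐ isopropenyl group (ene chlorination).
3. Ring C5 methyl and axial C4 hydroxyl ⇒ 1,4- then 1,2-hydride reduction of a 2-methylcyclohexenone.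
4. Key disconnection: the C1–O(angelate) bond ⇒ γ-selective (vinylogous) acyloxylation of the linear silyl dienol ether of (S)-carvone with angelic acid, trans to the isopropenyl group.
5. Ring order: the single carbocycle is taken intact from (S)-carvone; no ring is formed.

Assumption: compounds are numbered in the order they first appear in the forward steps (the overview uses names only); ring locants are those of the cyclohexyl ester (C1 O-angelate, C2 side chain, C4 O-acetyl, C5 methyl), and angelate means (2Z)-2-methylbut-2-enoate.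

**Step 1**
Reactants: 1 (S)-(+)-carvone
Product: 3 trimethyl{[(5R)-2-methyl-5-(prop-1-en-2-yl)cyclohexa-1,3-dien-1-yl]oxy}silane, via bromomagnesium dienolate 2 (not isolated)
Conditions: MeMgBr (1.3 equiv), FeCl3 (5 mol %), Et2O, −20 °C; then TMSCl, Et3N, DMPU, −20 → 23 °C; pentane filtration, used crude
Reagents that add atoms: chlorotrimethylsilane C[Si](C)(C)Cl; methylmagnesium bromide C[Mg]Br (gives only the MgBr of 2)
Why: Iron-catalysed γ-deprotonation of the enone by the Grignard base gives the linear (extended) dienolate and not the cross-conjugated one, and O-silylation traps it as the 1-siloxy-1,3-diene without touching the C5 stereocentre.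

**Step 2**
Reactants: 3 trimethyl{[(5R)-2-methyl-5-(prop-1-en-2-yl)cyclohexa-1,3-dien-1-yl]oxy}silane; 4 angelic acid
Product: 6 (1R,6S)-3-methyl-4-oxo-6-(prop-1-en-2-yl)cyclohex-2-en-1-yl (2Z)-2-methylbut-2-enoate, via bis(angeloyloxy)iodobenzene 5 (not isolated)
Conditions: PhIO (1.2 equiv), 4 (2.4 equiv), 4 Å MS, CH2Cl2, 23 °C, 1 h; then 3, TMSOTf (0.2 equiv), −78 → −40 °C; aq. NaHCO3
Reagents that add atoms: iodosylbenzene O=Ic1ccccc1 (gives only the PhI of 5; the acyloxy group of 6 comes from 4)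
Why: Proposed new method: vinylogous (γ) acyloxylation of a 1-siloxy-1,3-diene by a bis(acyloxy)-λ3-iodane made in the flask from PhIO and the free acid — TMSOTf-activated 5 exchanges silicon for trivalent iodine at the dienol oxygen to give an O-bound iodane dienolate that is electrophilic at carbon, the α-carbon is blocked by its methyl group so angelate adds to the γ-terminus in an SN2″ sense with loss of PhI, anti to the neighbouring isopropenyl group, which sets the 1R C–O stereocentre trans to C6; the closest known reaction type is the Lewis-acid-promoted α-acetoxylation of silyl enol ethers by PhI(OAc)2, of which the γ-selective, diastereoselective transfer of an α,β-unsaturated carboxylate to a dienol silane has not been shown.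

**Step 3**
Reactants: 6 (1R,6S)-3-methyl-4-oxo-6-(prop-1-en-2-yl)cyclohex-2-en-1-yl (2Z)-2-methylbut-2-enoate
Product: 9 (1R,2S,4R,5S)-4-hydroxy-5-methyl-2-(prop-1-en-2-yl)cyclohexyl (2Z)-2-methylbut-2-enoate, via lithium enolate 7 (not isolated), via saturated ketone 8 (not isolated)
Conditions: LiBH(s-Bu)3 (1.1 equiv), THF, −78 °C; AcOH (1.1 equiv), −78 → −20 °C; LiBH(s-Bu)3 (1.3 equiv), −78 °C; AcOH quench
Reagents that add atoms: lithium tri-sec-butylborohydride [Li+].CCC(C)[BH-](C(C)CC)C(C)CC (gives hydrogen and the Li of 7)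
Why: Selectride-type 1,4- then 1,2-reduction: conjugate hydride addition to the α-methyl, β-unsubstituted enone gives enolate 7, axial C-protonation places the methyl equatorial (5S), and the bulky hydride then attacks ketone 8 from the equatorial side to give the axial 4R alcohol cis to the methyl, while the hindered angelate and the isopropenyl group do not react at −78 °C.

**Step 4**
Reactants: 9 (1R,2S,4R,5S)-4-hydroxy-5-methyl-2-(prop-1-en-2-yl)cyclohexyl (2Z)-2-methylbut-2-enoate
Product: 10 (1R,2S,4R,5S)-2-(3-chloroprop-1-en-2-yl)-4-hydroxy-5-methylcyclohexyl (2Z)-2-methylbut-2-enoate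
Conditions: NCS (1.1 equiv), PhSeCl (5 mol %), CH2Cl2, 23 °C
Reagents that add atoms: N-chlorosuccinimide O=C1CCC(=O)N1Cl
Why: Selenium-catalysed ene-type allylic chlorination converts the only electron-rich alkene into the transposed 2-(chloromethyl)allyl unit (the angelate alkene is electron-poor and the alcohol is not oxidised), and no stereocentre is formed.

**Step 5**
Reactants: 10 (1R,2S,4R,5S)-2-(3-chloroprop-1-en-2-yl)-4-hydroxy-5-methylcyclohexyl (2Z)-2-methylbut-2-enoate; 11 3-methylbut-2-enal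
Product: 13 (1R,2S,4R,5S)-4-hydroxy-2-[(4R)-4-hydroxy-6-methylhepta-1,5-dien-2-yl]-5-methylcyclohexyl (2Z)-2-methylbut-2-enoate, via trimethylsilyl ether 12 (not isolated)
Conditions: CrCl3 (10 mol %), (R,R)-N,N′-bis(3,5-di-tert-butylsalicylidene)cyclohexane-1,2-diamine (10 mol %), Et3N (20 mol %), Mn powder (3 equiv), TMSCl (1.5 equiv), MeCN, 23 °C; then 10% aq. citric acid, THF
Reagents that add atoms: chlorotrimethylsilane C[Si](C)(C)Cl (gives only the SiMe3 of 12)
Why: Catalytic asymmetric Nozaki–Hiyama–Kishi allylation: the allylchromium adds 1,2 to the enal and ignores the esters, and the chiral chromium–salen complex sets C4′ as R by Re-face attack (the sense is checked on a model aldehyde and the antipodal ligand is used if it is reversed).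

**Step 6**
Reactants: 13 (1R,2S,4R,5S)-4-hydroxy-2-[(4R)-4-hydroxy-6-methylhepta-1,5-dien-2-yl]-5-methylcyclohexyl (2Z)-2-methylbut-2-enoate
Product: 14 (1R,2S,4R,5S)-4-hydroxy-2-[(2R,4R)-4-hydroxy-6-methylhept-5-en-2-yl]-5-methylcyclohexyl (2Z)-2-methylbut-2-enoate
Conditions: H2 (1 atm), RhCl(PPh3)3 (5 mol %), benzene–EtOH (1:1), 23 °C
Reagents that add atoms: none
Why: Substrate-controlled homogeneous hydrogenation: RhCl(PPh3)3 reduces only the 1,1-disubstituted alkene (the trisubstituted alkene and the enoate are inert), and with the =CH2 terminus eclipsing the ring C2–H the catalyst approaches the face away from the equatorial C1 acyloxy group, which sets the 2′R methyl stereocentre.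

**Step 7**
Reactants: 14 (1R,2S,4R,5S)-4-hydroxy-2-[(2R,4R)-4-hydroxy-6-methylhept-5-en-2-yl]-5-methylcyclohexyl (2Z)-2-methylbut-2-enoate
Product: 15 (1R,2S,4R,5S)-4-acetoxy-2-[(2R,4R)-4-acetoxy-6-methylhept-5-en-2-yl]-5-methylcyclohexyl (2Z)-2-methylbut-2-enoate
Conditions: Ac2O (4 equiv), pyridine, DMAP (5 mol %), CH2Cl2, 0 → 23 °C
Reagents that add atoms: acetic anhydride CC(=O)OC(C)=O
Why: DMAP-catalysed O-acylation esterifies the axial ring alcohol and the allylic alcohol with retention at both carbinol centres, and the mild temperature avoids Z to E isomerisation of the angelate.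

**Compound list**

1 | (S)-(+)-carvone, (5S)-2-methyl-5-(prop-1-en-2-yl)cyclohex-2-en-1-one | CC1=CC[C@@H](CC1=O)C(C)=C | starting material
2 | bromomagnesium (5R)-2-methyl-5-(prop-1-en-2-yl)cyclohexa-1,3-dien-1-olate | CC1=C(O[Mg]Br)C[C@@H](C(C)=C)C=C1 | intermediate
3 | trimethyl{[(5R)-2-methyl-5-(prop-1-en-2-yl)cyclohexa-1,3-dien-1-yl]oxy}silane | CC1=C(O[Si](C)(C)C)C[C@@H](C(C)=C)C=C1 | intermediate
4 | angelic acid, (2Z)-2-methylbut-2-enoic acid | C/C=C(/C)C(=O)O | starting material
5 | bis(angeloyloxy)iodobenzene, bis{[(2Z)-2-methylbut-2-enoyl]oxy}(phenyl)-λ3-iodane | C/C=C(/C)C(=O)OI(OC(=O)/C(C)=C\C)c1ccccc1 | intermediate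
6 | (1R,6S)-3-methyl-4-oxo-6-(prop-1-en-2-yl)cyclohex-2-en-1-yl (2Z)-2-methylbut-2-enoate | C/C=C(/C)C(=O)O[C@@H]1C=C(C)C(=O)C[C@H]1C(C)=C | intermediate
7 | lithium (4R,5S)-2-methyl-4-{[(2Z)-2-methylbut-2-enoyl]oxy}-5-(prop-1-en-2-yl)cyclohex-1-en-1-olate | C/C=C(/C)C(=O)O[C@@H]1CC(C)=C(O[Li])C[C@H]1C(C)=C | intermediate
8 | (1R,2S,5S)-5-methyl-4-oxo-2-(prop-1-en-2-yl)cyclohexyl (2Z)-2-methylbut-2-enoate | C/C=C(/C)C(=O)O[C@@H]1C[C@H](C)C(=O)C[C@H]1C(C)=C | intermediate
9 | (1R,2S,4R,5S)-4-hydroxy-5-methyl-2-(prop-1-en-2-yl)cyclohexyl (2Z)-2-methylbut-2-enoate | C/C=C(/C)C(=O)O[C@@H]1C[C@H](C)[C@H](O)C[C@H]1C(C)=C | intermediate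
10 | (1R,2S,4R,5S)-2-(3-chloroprop-1-en-2-yl)-4-hydroxy-5-methylcyclohexyl (2Z)-2-methylbut-2-enoate | C/C=C(/C)C(=O)O[C@@H]1C[C@H](C)[C@H](O)C[C@H]1C(=C)CCl | intermediate
11 | 3-methylbut-2-enal | CC(C)=CC=O | starting material
12 | (1R,2S,4R,5S)-4-hydroxy-5-methyl-2-[(4R)-6-methyl-4-(trimethylsilyloxy)hepta-1,5-dien-2-yl]cyclohexyl (2Z)-2-methylbut-2-enoate | C/C=C(/C)C(=O)O[C@@H]1C[C@H](C)[C@H](O)C[C@H]1C(=C)C[C@H](C=C(C)C)O[Si](C)(C)C | intermediate
13 | (1R,2S,4R,5S)-4-hydroxy-2-[(4R)-4-hydroxy-6-methylhepta-1,5-dien-2-yl]-5-methylcyclohexyl (2Z)-2-methylbut-2-enoate | C/C=C(/C)C(=O)O[C@@H]1C[C@H](C)[C@H](O)C[C@H]1C(=C)C[C@H](C=C(C)C)O | intermediate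
14 | (1R,2S,4R,5S)-4-hydroxy-2-[(2R,4R)-4-hydroxy-6-methylhept-5-en-2-yl]-5-methylcyclohexyl (2Z)-2-methylbut-2-enoate | C/C=C(/C)C(=O)O[C@@H]1C[C@H](C)[C@H](O)C[C@H]1[C@H](C)C[C@H](C=C(C)C)O | intermediate
15 | (1R,2S,4R,5S)-4-acetoxy-2-[(2R,4R)-4-acetoxy-6-methylhept-5-en-2-yl]-5-methylcyclohexyl (2Z)-2-methylbut-2-enoate (CNP0286954.1) | C/C=C(/C)C(=O)O[C@@H]1C[C@H](C)[C@H](OC(C)=O)C[C@H]1[C@H](C)C[C@H](C=C(C)C)OC(C)=O | target

**Step count and risks**

Total step count: 7. Longest linear sequence: 7 steps (1 → 15).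

Three steps most likely to fail:

Step 2 (the proposed new reaction). Possible failures are acyloxylation at the α- or α′-carbon, loss of a proton to give a carvacrol-type phenol, attack of the iodane on the isopropenyl group, or the cis ester if a C-bound iodane is displaced with inversion. The fallback uses known chemistry, sets out from 3 and comes back at 6. Vinylogous Rubottom oxidation of 3 with dimethyldioxirane (acetone/CH2Cl2, −78 °C) oxidises the distal diene bond anti to the isopropenyl group and gives (4R,5S)-4-hydroxy-2-methyl-5-(prop-1-en-2-yl)cyclohex-2-en-1-one F1. F1 is then esterified with 4 through the mixed anhydride (2,4,6-trichlorobenzoyl chloride, Et3N, toluene; then F1, DMAP cat., 23 °C) to give 6. This costs one extra step.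

Step 5 (C4′ stereocontrol). The β,β-disubstituted enal may give only modest facial selectivity with the chromium–salen catalyst. The fallback makes the carbinol centre by ketone reduction instead of carbonyl addition; it sets out from 10 and comes back at 14.
- Unselective Barbier allylation of 11 with 10 (Zn dust, aq. NH4Cl/THF) gives (1R,2S,4R,5S)-4-hydroxy-2-[(4RS)-4-hydroxy-6-methylhepta-1,5-dien-2-yl]-5-methylcyclohexyl (2Z)-2-methylbut-2-enoate F2.
- Hydrogenation as in step 6 gives (1R,2S,4R,5S)-4-hydroxy-2-[(2R,4RS)-4-hydroxy-6-methylhept-5-en-2-yl]-5-methylcyclohexyl (2Z)-2-methylbut-2-enoate F3.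
- MnO2 (CH2Cl2) oxidises only the allylic alcohol to (1R,2S,4R,5S)-4-hydroxy-5-methyl-2-[(2R)-6-methyl-4-oxohept-5-en-2-yl]cyclohexyl (2Z)-2-methylbut-2-enoate F4.
- Corey–Bakshi–Shibata reduction of F4 ((S)-2-methyl-CBS-oxazaborolidine, excess catecholborane, toluene, −78 °C; alkenyl arm as the larger group) gives 14.

Step 6 (C2′ stereocontrol). The sense and size of the facial bias rest on an allylic-strain model and may be low or reversed. The fallback swaps the roles of the two alkene termini; it sets out from 9 and comes back at 14.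
- Hydroformylation of the isopropenyl group of 9 (Rh(acac)(CO)2 1 mol %, PPh3 10 mol %, CO/H2 1:1, 20 bar, toluene, 80 °C) adds hydrogen to C2′ and the new carbon to the terminal CH2, giving (1R,2S,4R,5S)-4-hydroxy-5-methyl-2-[(2R)-4-oxobutan-2-yl]cyclohexyl (2Z)-2-methylbut-2-enoate F5.
- Asymmetric Nozaki–Hiyama–Kishi alkenylation of F5 with 1-bromo-2-methylprop-1-ene (CrCl2, NiCl2 cat., chiral sulfonamide ligand, THF) gives 14.
- Because the terminal carbon now becomes the chain and not the methyl, the same facial preference gives the opposite C2′ configuration, so this sequence is the matched one if step 6 is found to favour the 2′S epimer. If the ring exerts no bias in either sequence, the C2′ epimers must be separated.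

**Further compounds**

F1 | step 2 | (4R,5S)-4-hydroxy-2-methyl-5-(prop-1-en-2-yl)cyclohex-2-en-1-one | O[C@@H]1C=C(C)C(=O)C[C@H]1C(C)=C
F2 | step 5 | (1R,2S,4R,5S)-4-hydroxy-2-[(4RS)-4-hydroxy-6-methylhepta-1,5-dien-2-yl]-5-methylcyclohexyl (2Z)-2-methylbut-2-enoate | C/C=C(/C)C(=O)O[C@@H]1C[C@H](C)[C@H](O)C[C@H]1C(=C)CC(O)C=C(C)C
F3 | step 5 | (1R,2S,4R,5S)-4-hydroxy-2-[(2R,4RS)-4-hydroxy-6-methylhept-5-en-2-yl]-5-methylcyclohexyl (2Z)-2-methylbut-2-enoate | C/C=C(/C)C(=O)O[C@@H]1C[C@H](C)[C@H](O)C[C@H]1[C@H](C)CC(O)C=C(C)C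
F4 | step 5 | (1R,2S,4R,5S)-4-hydroxy-5-methyl-2-[(2R)-6-methyl-4-oxohept-5-en-2-yl]cyclohexyl (2Z)-2-methylbut-2-enoate | C/C=C(/C)C(=O)O[C@@H]1C[C@H](C)[C@H](O)C[C@H]1[C@H](C)CC(=O)C=C(C)C
F5 | step 6 | (1R,2S,4R,5S)-4-hydroxy-5-methyl-2-[(2R)-4-oxobutan-2-yl]cyclohexyl (2Z)-2-methylbut-2-enoate | C/C=C(/C)C(=O)O[C@@H]1C[C@H](C)[C@H](O)C[C@H]1[C@H](C)CC=O
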